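The plan hinges on assembling ring B, the central para-phenylene, from two non-aromatic partners. In the target, C1 of ring B holds the enone carbon of the ring A chalcone and C4 the oxygen of the diaryl ether to ring C. Methyl coumalate supplies four ring carbons with C1 already carboxylated; an alkyne carrying the ether oxygen supplies the other two, one of them C4. The precursor is thus a terminal aryl ethynyl ether in which ring C, its phenols masked as methyl ethers, is already bound to the alkyne through oxygen. One cycloaddition with loss of CO2 should form two C–C bonds and ring B, ester and aryloxy group para. Routine chalcone chemistry follows.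

Key step: step 4

Remark (assumption): ring A is the 2,4-dioxygenated benzoyl ring, ring B the central para-phenylene, ring C the 1-aryloxy-2,4-dioxygenated ring that carries the second enone at C5, and ring D the 4-oxygenated phenyl ring. The target has no stereocentre, both alkenes are (E), and intermediates 11 and 16 are racemic.

Step 1
Reactants: 1 2,4-dimethoxybenzaldehyde
Product: 3 2,4-dimethoxyphenol, via aryl formate 2 (not isolated)
Conditions: 30% H2O2, cat. H2SO4, MeOH, rt
Reagents that add atoms: hydrogen peroxide, OO
Why: Acid-catalysed Dakin oxidation, in which hydroperoxide adds to the aldehyde, the electron-rich aryl group migrates to oxygen (Baeyer–Villiger-type shift favoured by the ortho and para methoxy donors) to give formate 2, and methanol transesterifies 2 to the phenol in the same flask.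

Step 2
Reactants: 3 2,4-dimethoxyphenol; 4 trichloroethylene
Product: 6 (E)-1-[(1,2-dichloroethenyl)oxy]-2,4-dimethoxybenzene, via dichloroacetylene 5 (not isolated)
Conditions: K2CO3, DMF, 70 °C
Reagents that add atoms: none
Why: Base-mediated dehydrochlorination of 4 gives dichloroacetylene 5 at low stationary concentration, and anti addition of the phenoxide across it (nucleophilic addition then protonation) is the standard entry to (E)-1,2-dichlorovinyl aryl ethers.

Step 3
Reactants: 6 (E)-1-[(1,2-dichloroethenyl)oxy]-2,4-dimethoxybenzene
Product: 9 1-(ethynyloxy)-2,4-dimethoxybenzene, via chloroalkynyl ether 7 (not isolated), via lithium acetylide 8 (not isolated)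
Conditions: n-BuLi (2.3 equiv), THF, −78 → −40 °C; then H2O, −78 → 0 °C
Reagents that add atoms: none
Why: Dehydrochlorination by n-BuLi gives chloroalkyne 7, chlorine–lithium exchange with the second equivalent gives acetylide 8, and cold, non-acidic protonation should release the terminal ynol ether (the established dichlorovinyl ether route to alkynyl ethers), which is kept cold in solution and used at once because it is acid-sensitive and self-reactive.

Step 4
Reactants: 9 1-(ethynyloxy)-2,4-dimethoxybenzene; 10 methyl coumalate
Product: 12 methyl 4-(2,4-dimethoxyphenoxy)benzoate, via bicyclic lactone adduct 11 (not isolated)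
Conditions: PhMe, 100 °C, N2, 9 added slowly to 10 (1.5 equiv)
Reagents that add atoms: none
Why: The electron-poor diene of 10 (C3=C4–C5=C6) and the electron-rich alkyne of 9 combine in an inverse-electron-demand Diels–Alder reaction in which the nucleophilic terminal CH of 9 bonds to C6 and the oxygen-bearing carbon to C3, giving lactone-bridged adduct 11, which then expels CO2 by retro-[4+2] under the same heating. The closest known chemistry is the thermal cycloaddition–decarboxylation of coumalate esters with enol ethers, ketene acetals, ynamines and plain alkynes, which leads to para-substituted benzoates. Ring B is closed by an intermolecular [4+2] cycloaddition that forms both new C–C bonds of a six-membered carbocycle, and it becomes aromatic when the O–C(=O) bridge leaves. The two bridgehead stereocentres of 11 are transient and are erased on aromatisation, so no stereocontrol is needed. The step needs para rather than meta orientation, and this is secured by matched polarisation: C6 is the electrophilic end of the dienyl ester and lactone system, and the terminal carbon is the nucleophilic β-position of the ynol ether. Slow addition of 9 to an excess of 10 keeps the self-reactive alkyne dilute, and because its oxygen substituent is an aryl ring the alkyne lacks the O–C–C–H array through which alkyl ynol ethers split into ketene and alkene on heating.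

Step 5
Reactants: 12 methyl 4-(2,4-dimethoxyphenoxy)benzoate
Product: 13 [4-(2,4-dimethoxyphenoxy)phenyl]methanol
Conditions: LiAlH4, THF, 0 °C
Reagents that add atoms: none
Why: Hydride reduction of an aryl ester to the benzylic alcohol with LiAlH4 is routine, and the diaryl ether and methyl ethers are inert to it.

Step 6
Reactants: 13 [4-(2,4-dimethoxyphenoxy)phenyl]methanol
Product: 14 4-(2,4-dimethoxyphenoxy)benzaldehyde
Conditions: MnO2, CH2Cl2, rt
Reagents that add atoms: none
Why: MnO2 oxidises benzylic alcohols selectively to aldehydes without over-oxidation and leaves the electron-rich ring C untouched.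

Step 7
Reactants: 14 4-(2,4-dimethoxyphenoxy)benzaldehyde; 15 2,4-dimethoxyacetophenone
Product: 17 (E)-1-(2,4-dimethoxyphenyl)-3-[4-(2,4-dimethoxyphenoxy)phenyl]prop-2-en-1-one, via aldol adduct 16 (not isolated)
Conditions: KOH, EtOH/H2O, rt
Reagents that add atoms: none
Why: Claisen–Schmidt condensation, in which the enolate of 15 adds to the non-enolisable aldehyde and aldol 16 dehydrates by E1cB to the conjugated enone, whose (E) geometry is the thermodynamic outcome.

Step 8
Reactants: 18 (E)-4-methoxycinnamic acid
Product: 19 (E)-4-methoxycinnamoyl chloride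
Conditions: (COCl)2, cat. DMF, CH2Cl2, 0 °C → rt
Reagents that add atoms: oxalyl chloride, O=C(Cl)C(=O)Cl
Why: Standard conversion of a carboxylic acid into its chloride by oxalyl chloride with DMF catalysis (chloroiminium activation), which does not touch the (E) alkene and gives a crude chloride that is used directly.

Step 9
Reactants: 17 (E)-1-(2,4-dimethoxyphenyl)-3-[4-(2,4-dimethoxyphenoxy)phenyl]prop-2-en-1-one; 19 (E)-4-methoxycinnamoyl chloride
Product: 20 (E)-1-(2,4-dimethoxyphenyl)-3-[4-(2,4-dimethoxy-5-[(E)-3-(4-methoxyphenyl)prop-2-enoyl]phenoxy)phenyl]prop-2-en-1-one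
Conditions: AlCl3 (3 equiv), CH2Cl2, −10 → 0 °C
Reagents that add atoms: none
Why: Friedel–Crafts acylation, in which the acylium ion from 19 should attack C5 of ring C (para to the 2-methoxy and ortho to the 4-methoxy group, whereas C3 between the two methoxy groups is shielded), while ring A is deactivated by its Lewis-acid-bound carbonyl and ring B by the enone, and the low temperature keeps conjugate arylation and chelation-assisted demethylation slow (a methyl ether lost next to a carbonyl here would be removed in step 10 anyway).

Step 10
Reactants: 20 (E)-1-(2,4-dimethoxyphenyl)-3-[4-(2,4-dimethoxy-5-[(E)-3-(4-methoxyphenyl)prop-2-enoyl]phenoxy)phenyl]prop-2-en-1-one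
Product: 21 (E)-1-(2,4-dihydroxyphenyl)-3-[4-(2,4-dihydroxy-5-[(E)-3-(4-hydroxyphenyl)prop-2-enoyl]phenoxy)phenyl]prop-2-en-1-one
Conditions: BBr3 (10 equiv), CH2Cl2, −78 °C → rt; then H2O
Reagents that add atoms: none
Why: BBr3 coordinates each methoxy oxygen and bromide removes the methyl group by SN2 to give aryl borates that water hydrolyses to the five phenols, while the diaryl ether (no sp3 carbon on oxygen) and both (E)-enones are expected to persist, as in the usual demethylation of polymethoxychalcones.

Compound list
1 | 2,4-dimethoxybenzaldehyde | COc1ccc(C=O)c(OC)c1 | starting material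
2 | 2,4-dimethoxyphenyl formate (not isolated) | COc1ccc(OC=O)c(OC)c1 | intermediate
3 | 2,4-dimethoxyphenol | COc1ccc(O)c(OC)c1 | intermediate
4 | trichloroethylene | ClC=C(Cl)Cl | starting material
5 | dichloroacetylene (not isolated) | ClC#CCl | intermediate
6 | (E)-1-[(1,2-dichloroethenyl)oxy]-2,4-dimethoxybenzene (the two chlorine atoms trans) | COc1ccc(O/C(Cl)=C\Cl)c(OC)c1 | intermediate
7 | 1-[(chloroethynyl)oxy]-2,4-dimethoxybenzene (not isolated) | COc1ccc(OC#CCl)c(OC)c1 | intermediate
8 | [(2,4-dimethoxyphenoxy)ethynyl]lithium (not isolated) | [Li]C#COc1ccc(OC)cc1OC | intermediate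
9 | 1-(ethynyloxy)-2,4-dimethoxybenzene | C#COc1ccc(OC)cc1OC | intermediate
10 | methyl coumalate (methyl 2-oxo-2H-pyran-5-carboxylate) | COC(=O)c1ccc(=O)oc1 | starting material
11 | methyl 8-(2,4-dimethoxyphenoxy)-3-oxo-2-oxabicyclo[2.2.2]octa-5,7-diene-6-carboxylate (racemic, not isolated; ester on the alkene carbon next to the O-bearing bridgehead, aryloxy group on the alkene carbon next to the carbonyl-side bridgehead) | O=C1OC2C=C(Oc3ccc(OC)cc3OC)C1C=C2C(=O)OC | intermediate
12 | methyl 4-(2,4-dimethoxyphenoxy)benzoate | COC(=O)c1ccc(Oc2ccc(OC)cc2OC)cc1 | intermediate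
13 | [4-(2,4-dimethoxyphenoxy)phenyl]methanol | OCc1ccc(Oc2ccc(OC)cc2OC)cc1 | intermediate
14 | 4-(2,4-dimethoxyphenoxy)benzaldehyde | O=Cc1ccc(Oc2ccc(OC)cc2OC)cc1 | intermediate
15 | 2,4-dimethoxyacetophenone | COc1ccc(C(C)=O)c(OC)c1 | starting material
16 | 1-(2,4-dimethoxyphenyl)-3-[4-(2,4-dimethoxyphenoxy)phenyl]-3-hydroxypropan-1-one (racemic, not isolated) | COc1ccc(C(=O)CC(O)c2ccc(Oc3ccc(OC)cc3OC)cc2)c(OC)c1 | intermediate
17 | (E)-1-(2,4-dimethoxyphenyl)-3-[4-(2,4-dimethoxyphenoxy)phenyl]prop-2-en-1-one | COc1ccc(C(=O)/C=C/c2ccc(Oc3ccc(OC)cc3OC)cc2)c(OC)c1 | intermediate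
18 | (E)-4-methoxycinnamic acid | COc1ccc(/C=C/C(=O)O)cc1 | starting material
19 | (E)-4-methoxycinnamoyl chloride | COc1ccc(/C=C/C(Cl)=O)cc1 | intermediate
20 | (E)-1-(2,4-dimethoxyphenyl)-3-[4-(2,4-dimethoxy-5-[(E)-3-(4-methoxyphenyl)prop-2-enoyl]phenoxy)phenyl]prop-2-en-1-one | O=C(/C=C/c1ccc(Oc2cc(C(=O)/C=C/c3ccc(OC)cc3)c(OC)cc2OC)cc1)c1ccc(OC)cc1OC | intermediate
21 | (E)-1-(2,4-dihydroxyphenyl)-3-[4-(2,4-dihydroxy-5-[(E)-3-(4-hydroxyphenyl)prop-2-enoyl]phenoxy)phenyl]prop-2-en-1-one | O=C(/C=C/c1ccc(Oc2cc(C(=O)/C=C/c3ccc(O)cc3)c(O)cc2O)cc1)c1ccc(O)cc1O | target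

Total step count: 10. Longest linear sequence: 9 steps (steps 1 to 7, then 9 and 10); step 8 is a one-step side branch.

Steps most likely to fail

Step 4. The terminal aryl ynol ether may oligomerise or be lost to adventitious hydration faster than it is captured by the pyrone, and any erosion of the para orientation would give an inseparable meta isomer. The fallback gives up the cycloaddition and forms the diaryl ether by nucleophilic aromatic substitution. It sets out from phenol 3, which with 4-fluorobenzaldehyde and K2CO3 in DMF at 120 °C should give aldehyde 14 directly, where it rejoins the route before step 7. No compound outside the list is made on this detour (entry F0).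

Step 9. With the Lewis acid bound to the chalcone carbonyl of 17, three processes may compete with acylation: chelation-assisted loss of the neighbouring methyl ether followed by ring closure, conjugate arylation of the activated enone by ring C of a second molecule, and sluggish acylium transfer. The fallback moves the acylation to a stage where no chalcone and no ring A are present. It sets out from aldehyde 14, which with chloride 19 and AlCl3 in CH2Cl2 at 0 °C should give 4-{2,4-dimethoxy-5-[(E)-3-(4-methoxyphenyl)prop-2-enoyl]phenoxy}benzaldehyde F1. Claisen–Schmidt condensation of F1 with ketone 15 (KOH, EtOH, rt) would pass through the aldol adduct 1-(2,4-dimethoxyphenyl)-3-hydroxy-3-(4-{2,4-dimethoxy-5-[(E)-3-(4-methoxyphenyl)prop-2-enoyl]phenoxy}phenyl)propan-1-one F2, which is not isolated, and comes back to the route at 20.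

Step 10. Ether cleavage may stop short at the least activated methyl ether (ring D), and the acid released may close the freed 2'-hydroxychalcone units to flavanones or add across the enones. The fallback removes the methyl groups before the second enone exists and never methylates ring D. It sets out from chalcone 17, which with acetyl chloride and AlCl3 in CH2Cl2 at 0 °C should give (E)-3-[4-(5-acetyl-2,4-dimethoxyphenoxy)phenyl]-1-(2,4-dimethoxyphenyl)prop-2-en-1-one F3. BBr3 in CH2Cl2 would then give (E)-3-[4-(5-acetyl-2,4-dihydroxyphenoxy)phenyl]-1-(2,4-dihydroxyphenyl)prop-2-en-1-one F4, with only one enone exposed and four activated ethers to cleave. Claisen–Schmidt condensation of F4 with 4-hydroxybenzaldehyde in concentrated aqueous KOH and EtOH keeps the chalcone open as its phenoxide. It would pass through the aldol adduct (E)-1-(2,4-dihydroxyphenyl)-3-(4-{2,4-dihydroxy-5-[3-hydroxy-3-(4-hydroxyphenyl)propanoyl]phenoxy}phenyl)prop-2-en-1-one F5, which is not isolated, and arrives at target 21 after cold acidification.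

Further compounds
F0 | step 4 | none | none
F1 | step 9 | 4-{2,4-dimethoxy-5-[(E)-3-(4-methoxyphenyl)prop-2-enoyl]phenoxy}benzaldehyde | O=Cc1ccc(Oc2cc(C(=O)/C=C/c3ccc(OC)cc3)c(OC)cc2OC)cc1
F2 | step 9 | 1-(2,4-dimethoxyphenyl)-3-hydroxy-3-(4-{2,4-dimethoxy-5-[(E)-3-(4-methoxyphenyl)prop-2-enoyl]phenoxy}phenyl)propan-1-one (racemic, not isolated) | COc1ccc(C(=O)CC(O)c2ccc(Oc3cc(C(=O)/C=C/c4ccc(OC)cc4)c(OC)cc3OC)cc2)c(OC)c1
F3 | step 10 | (E)-3-[4-(5-acetyl-2,4-dimethoxyphenoxy)phenyl]-1-(2,4-dimethoxyphenyl)prop-2-en-1-one | CC(=O)c1cc(Oc2ccc(/C=C/C(=O)c3ccc(OC)cc3OC)cc2)c(OC)cc1OC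
F4 | step 10 | (E)-3-[4-(5-acetyl-2,4-dihydroxyphenoxy)phenyl]-1-(2,4-dihydroxyphenyl)prop-2-en-1-one | CC(=O)c1cc(Oc2ccc(/C=C/C(=O)c3ccc(O)cc3O)cc2)c(O)cc1O
F5 | step 10 | (E)-1-(2,4-dihydroxyphenyl)-3-(4-{2,4-dihydroxy-5-[3-hydroxy-3-(4-hydroxyphenyl)propanoyl]phenoxy}phenyl)prop-2-en-1-one (racemic, not isolated) | O=C(CC(O)c1ccc(O)cc1)c1cc(Oc2ccc(/C=C/C(=O)c3ccc(O)cc3O)cc2)c(O)cc1O
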